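**Plan**

1. Retrosynthesis: the seven phenols are masked as benzyl ethers, removed in one final hydrogenolysis. The C4(upper pyran)–C8(lower benzo ring) bond and the upper C3–O bond are then cut together, which unravels the upper unit to a 2-aryl-2H-chromene (flav-3-ene), one oxygen atom and the C8–H of a protected 6-methylcatechin.
2. Enabling feature: upper C4 is benzylic to ring A, conjugated through C4a with the C7 oxygen, and lies next to the C3 carbinol, so C3/C4 are the two carbons of a polarised epoxide. In the lower 5,7-dioxygenated ring C6 carries the methyl group, so C8 (between C8a–O1 and C7–O) is the only nucleophilic C–H.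
3. Lower unit (steps 1–5): from (+)-catechin, which brings its pyran ring; benzylation, C8 bromide as blocking group, C6 iodination and Negishi methylation, debromination.
4. Upper unit (steps 6–9): a chromone (pyran ring present) is arylated at C2 by asymmetric 1,4-addition, then reduced and dehydrated to the flav-3-ene.
5. Union and end game: one-flask epoxidation and arylative epoxide opening (step 10), then global hydrogenolysis (step 11).
6. Stereochemistry: lower C2/C3 come from (+)-catechin; upper C2 from the catalyst; upper C3 from C2 (epoxidation anti to the aryl group); upper C4 from C3 (anti opening), giving the 2,3-trans-3,4-trans arrangement.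

Key step: step 10

Remark: the target is read as the (4α→8) all-trans dimer, (2R,3S,4S) in the upper and (2R,3S) in the lower unit; chiral ligand antipodes are specified by the product configuration they must give (2S-flavanone), to be assigned against a racemic reference.

**Route**

Step 1
Reactants: 1 (+)-catechin
Product: 2 5,7,3',4'-tetra-O-benzyl-(+)-catechin
Conditions: BnBr (4.2 equiv), K2CO3, DMF, 0 °C to rt, Ar
Reagents that add atoms: benzyl bromide, BrCc1ccccc1
Why: Williamson etherification alkylates the four phenols, while the much less acidic secondary 3-OH stays free and C2/C3 are untouched.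

Step 2
Reactants: 2 5,7,3',4'-tetra-O-benzyl-(+)-catechin
Product: 3 8-bromo-5,7,3',4'-tetra-O-benzyl-(+)-catechin
Conditions: NBS (1.0 equiv), CH2Cl2, −78 °C to rt
Reagents that add atoms: N-bromosuccinimide, O=C1CCC(=O)N1Br
Why: Electrophilic aromatic bromination of the trioxygenated ring should follow the established C8 preference of benzyl-protected catechins and installs a removable blocking group.

Step 3
Reactants: 3 8-bromo-5,7,3',4'-tetra-O-benzyl-(+)-catechin
Product: 4 8-bromo-6-iodo-5,7,3',4'-tetra-O-benzyl-(+)-catechin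
Conditions: NIS (1.1 equiv), CH2Cl2/MeCN, 0 °C to rt, dark
Reagents that add atoms: N-iodosuccinimide, O=C1CCC(=O)N1I
Why: Electrophilic aromatic iodination can only reach C6, the last free carbon of the trioxygenated ring (C8 blocked), which is far more nucleophilic than the catechol diether ring; the known 6,8-dihalogenation of this ring is the analogy.

Step 4
Reactants: 4 8-bromo-6-iodo-5,7,3',4'-tetra-O-benzyl-(+)-catechin
Product: 5 8-bromo-6-methyl-5,7,3',4'-tetra-O-benzyl-(+)-catechin
Conditions: MeZnCl (3 equiv), PdCl2(dppf) (5 mol %), THF, 45 °C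
Reagents that add atoms: methylzinc chloride, C[Zn]Cl
Why: Negishi cross-coupling, in which oxidative addition into C–I is much faster than into the hindered, electron-rich C–Br bond at this temperature, so methyl should be delivered to C6 only (one equivalent of the zinc reagent is consumed by the 3-OH).

Step 5
Reactants: 5 8-bromo-6-methyl-5,7,3',4'-tetra-O-benzyl-(+)-catechin
Product: 7 5,7,3',4'-tetra-O-benzyl-6-methyl-(+)-catechin, via dilithio species 6 (not isolated)
Conditions: n-BuLi (2.2 equiv), THF, −78 °C; then MeOH, −78 °C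
Reagents that add atoms: none
Why: Bromine–lithium exchange after alkoxide formation, then protonation, removes the blocking group and frees C8–H without touching a stereocentre.

Step 6
Reactants: 8 7-hydroxy-4H-chromen-4-one
Product: 9 7-(benzyloxy)-4H-chromen-4-one
Conditions: BnBr (1.1 equiv), K2CO3, acetone, reflux
Reagents that add atoms: benzyl bromide, BrCc1ccccc1
Why: Williamson etherification of the acidic, vinylogous-acid 7-OH.

Step 7
Reactants: 9 7-(benzyloxy)-4H-chromen-4-one; 10 [3,4-bis(benzyloxy)phenyl]boronic acid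
Product: 11 (2S)-7-(benzyloxy)-2-[3,4-bis(benzyloxy)phenyl]chroman-4-one
Conditions: 10 (2 equiv), [Rh(OH)(cod)]2 (2.5 mol %), electron-poor atropisomeric bisphosphine (MeO-F12-BIPHEP type, antipode giving 2S), toluene/H2O 10:1, 30 °C, no base
Reagents that add atoms: none
Why: Rhodium-catalysed asymmetric 1,4-addition (Hayashi–Miyaura) of an arylboronic acid to a chromone, in which the chiral ligand controls the face of aryl–Rh insertion into C2=C3 and so sets C2; base-free conditions avoid retro-oxa-Michael racemisation.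

Step 8
Reactants: 11 (2S)-7-(benzyloxy)-2-[3,4-bis(benzyloxy)phenyl]chroman-4-one
Product: 12 (2S,4S)-7-(benzyloxy)-2-[3,4-bis(benzyloxy)phenyl]chroman-4-ol (2,4-cis)
Conditions: NaBH4, THF/MeOH, −10 °C
Reagents that add atoms: none
Why: Hydride reduction by axial attack on the half-chair with equatorial 2-aryl should give the 2,4-cis alcohol; the C4 configuration is lost in the next step and C2 is not affected.

Step 9
Reactants: 12 (2S,4S)-7-(benzyloxy)-2-[3,4-bis(benzyloxy)phenyl]chroman-4-ol
Product: 14 (2S)-7-(benzyloxy)-2-[3,4-bis(benzyloxy)phenyl]-2H-chromene, via C4 mesylate 13 (not isolated)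
Conditions: MsCl (1.5 equiv), Et3N (4 equiv), CH2Cl2, 0 °C to rt, dark; used at once
Reagents that add atoms: none
Why: Mesylation and E1-type elimination under amine buffering: the 4-mesylate ionises (stabilised by O1 and the para 7-benzyloxy group) and loses H3, and the absence of acid should prevent dimerisation and C2 epimerisation.

Step 10
Reactants: 14 (2S)-7-(benzyloxy)-2-[3,4-bis(benzyloxy)phenyl]-2H-chromene; 7 5,7,3',4'-tetra-O-benzyl-6-methyl-(+)-catechin
Product: 16 7,3',4'-tri-O-benzylfisetinidol-(4α→8)-5,7,3',4'-tetra-O-benzyl-6-methylcatechin, via epoxyflavan 15 (not isolated)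
Conditions: DMDO (1.05 equiv, acetone), CH2Cl2, −40 °C; volatiles removed cold; then 7 (1.5 equiv), CH2Cl2/HFIP 4:1, −40 to 0 °C
Reagents that add atoms: dimethyldioxirane, CC1(C)OO1
Why: Dimethyldioxirane transfers oxygen to the electron-rich C3=C4 bond of 14 through a concerted spiro transition state on the face anti to the C2 aryl group, so the oxirane of 15 (the only ring closed, by one-step oxygen-atom transfer and not by cyclisation of a chain) fixes C3 as S from C2. In hexafluoroisopropanol the hydrogen-bonded epoxide lengthens its C4–O bond, because C4 is benzylic to ring A and conjugated through C4a with the C7 benzyloxy oxygen, and the developing cation is taken by C8 of 7 in a Friedel–Crafts substitution followed by rearomatisation. The closest known reaction type is the fluorinated-alcohol- or Lewis-acid-promoted arylative opening of benzylic epoxides (styrene and chromene oxides) by alkoxyarenes, together with the Lewis-acid coupling of C4-oxygenated flavan-3-ols with flavan nucleophiles. C4 is set as S by attack anti to the C3–O bond (inversion in the tight ion pair; in the fully ionised limit the same face is favoured because it leads to the all-equatorial 2,3-trans-3,4-trans half-chair). The step needs site selectivity on 7, secured because C8 is the only unsubstituted carbon of the 5,7-dioxygenated ring (C6 bears the methyl group) and the catechol diether ring is far less nucleophilic, and it needs C- over O-alkylation, secured by the hindered secondary 3-hydroxyl groups and the high π-nucleophilicity of the ring. Arylation must outrun the 1,2-hydride shift to the flavan-3-one, which is addressed by excess 7, low temperature and complete consumption of 14 before activation.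

Step 11
Reactants: 16 7,3',4'-tri-O-benzylfisetinidol-(4α→8)-5,7,3',4'-tetra-O-benzyl-6-methylcatechin
Product: 17 fisetinidol-(4α→8)-6-methylcatechin (CNP0288113.1)
Conditions: H2 (1 atm), Pd(OH)2/C, THF/MeOH/H2O, rt; filtration and lyophilisation under Ar
Reagents that add atoms: none
Why: Hydrogenolysis of the seven aryl benzyl ethers over Pearlman's catalyst under neutral conditions should leave the C4–C8 bond, the benzylic C2–O1 bonds and all five stereocentres intact, as in established proanthocyanidin deprotections.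

**Compound list**

1 | (+)-catechin, (2R,3S)-2-(3,4-dihydroxyphenyl)chromane-3,5,7-triol | c1c(O)c2c(cc1O)O[C@H](c1ccc(O)c(O)c1)[C@@H](O)C2 | starting material
2 | 5,7,3',4'-tetra-O-benzyl-(+)-catechin, (2R,3S)-5,7-bis(benzyloxy)-2-[3,4-bis(benzyloxy)phenyl]chroman-3-ol | c1c(OCc3ccccc3)c2c(cc1OCc3ccccc3)O[C@H](c1ccc(OCc3ccccc3)c(OCc3ccccc3)c1)[C@@H](O)C2 | intermediate
3 | (2R,3S)-5,7-bis(benzyloxy)-2-[3,4-bis(benzyloxy)phenyl]-8-bromochroman-3-ol | c1c(OCc3ccccc3)c2c(c(Br)c1OCc3ccccc3)O[C@H](c1ccc(OCc3ccccc3)c(OCc3ccccc3)c1)[C@@H](O)C2 | intermediate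
4 | (2R,3S)-5,7-bis(benzyloxy)-2-[3,4-bis(benzyloxy)phenyl]-8-bromo-6-iodochroman-3-ol | Ic1c(OCc3ccccc3)c2c(c(Br)c1OCc3ccccc3)O[C@H](c1ccc(OCc3ccccc3)c(OCc3ccccc3)c1)[C@@H](O)C2 | intermediate
5 | (2R,3S)-5,7-bis(benzyloxy)-2-[3,4-bis(benzyloxy)phenyl]-8-bromo-6-methylchroman-3-ol | Cc1c(OCc3ccccc3)c2c(c(Br)c1OCc3ccccc3)O[C@H](c1ccc(OCc3ccccc3)c(OCc3ccccc3)c1)[C@@H](O)C2 | intermediate
6 | C8-lithio lithium 3-alkoxide derived from 5 | Cc1c(OCc3ccccc3)c2c(c([Li])c1OCc3ccccc3)O[C@H](c1ccc(OCc3ccccc3)c(OCc3ccccc3)c1)[C@@H](O[Li])C2 | intermediate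
7 | 5,7,3',4'-tetra-O-benzyl-6-methyl-(+)-catechin, (2R,3S)-5,7-bis(benzyloxy)-2-[3,4-bis(benzyloxy)phenyl]-6-methylchroman-3-ol | Cc1c(OCc3ccccc3)c2c(cc1OCc3ccccc3)O[C@H](c1ccc(OCc3ccccc3)c(OCc3ccccc3)c1)[C@@H](O)C2 | intermediate
8 | 7-hydroxy-4H-chromen-4-one | O=c1ccoc2cc(O)ccc12 | starting material
9 | 7-(benzyloxy)-4H-chromen-4-one | O=c1ccoc2cc(OCc3ccccc3)ccc12 | intermediate
10 | [3,4-bis(benzyloxy)phenyl]boronic acid | OB(O)c1ccc(OCc2ccccc2)c(OCc2ccccc2)c1 | starting material
11 | (2S)-7-(benzyloxy)-2-[3,4-bis(benzyloxy)phenyl]chroman-4-one | O=C1c2ccc(OCc3ccccc3)cc2O[C@H](c2ccc(OCc3ccccc3)c(OCc3ccccc3)c2)C1 | intermediate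
12 | (2S,4S)-7-(benzyloxy)-2-[3,4-bis(benzyloxy)phenyl]chroman-4-ol (2,4-cis) | O[C@@H]1c2ccc(OCc3ccccc3)cc2O[C@H](c2ccc(OCc3ccccc3)c(OCc3ccccc3)c2)C1 | intermediate
13 | (2S,4S)-7-(benzyloxy)-2-[3,4-bis(benzyloxy)phenyl]chroman-4-yl methanesulfonate | CS(=O)(=O)O[C@@H]1c2ccc(OCc3ccccc3)cc2O[C@H](c2ccc(OCc3ccccc3)c(OCc3ccccc3)c2)C1 | intermediate
14 | (2S)-7-(benzyloxy)-2-[3,4-bis(benzyloxy)phenyl]-2H-chromene | C1=Cc2ccc(OCc3ccccc3)cc2O[C@@H]1c1ccc(OCc2ccccc2)c(OCc2ccccc2)c1 | intermediate
15 | (2R,3S,4S)-7-(benzyloxy)-2-[3,4-bis(benzyloxy)phenyl]-3,4-epoxychromane (flavan numbering; oxirane anti to the 2-aryl group) | O1[C@H]2c3ccc(OCc4ccccc4)cc3O[C@H](c3ccc(OCc4ccccc4)c(OCc4ccccc4)c3)[C@@H]12 | intermediate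
16 | (2R,3S)-5,7-bis(benzyloxy)-2-[3,4-bis(benzyloxy)phenyl]-8-{(2R,3S,4S)-7-(benzyloxy)-2-[3,4-bis(benzyloxy)phenyl]-3-hydroxychroman-4-yl}-6-methylchroman-3-ol | Cc1c(OCc5ccccc5)c2c(c([C@@H]3c4ccc(OCc5ccccc5)cc4O[C@H](c4ccc(OCc5ccccc5)c(OCc5ccccc5)c4)[C@H]3O)c1OCc5ccccc5)O[C@H](c1ccc(OCc5ccccc5)c(OCc5ccccc5)c1)[C@@H](O)C2 | intermediate
17 | (2R,3S)-8-[(2R,3S,4S)-2-(3,4-dihydroxyphenyl)-3,7-dihydroxychroman-4-yl]-2-(3,4-dihydroxyphenyl)-6-methylchromane-3,5,7-triol, fisetinidol-(4α→8)-6-methylcatechin | Cc1c(O)c2c(c([C@@H]3c4ccc(O)cc4O[C@H](c4ccc(O)c(O)c4)[C@H]3O)c1O)O[C@H](c1ccc(O)c(O)c1)[C@@H](O)C2 | target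

**Count and risks**

Total step count: 11. Longest linear sequence: 7 (steps 1–5, 10, 11).

Most likely to fail:

Step 10. The ionised epoxide may undergo a 1,2-hydride shift to the flavan-3-one faster than it is arylated, or the anti opening may erode through a long-lived cation. Fallback: setting out from 14, catalytic OsO4/NMO dihydroxylation anti to the 2-aryl group should give the 2,3-trans-3,4-cis diol (2R,3S,4S)-7-(benzyloxy)-2-[3,4-bis(benzyloxy)phenyl]chromane-3,4-diol F1. Ionisation of the C4 hydroxyl of F1 with TMSOTf in CH2Cl2 at −78 °C in the presence of 7 (Friedel–Crafts coupling of a flavan-3,4-diol, attack trans to the C3 oxygen) should return to the route at 16.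

Step 7. Insertion into the electron-rich 7-alkoxychromone may be slow relative to protodeboronation, or facial discrimination may be insufficient. Fallback: setting out from 9 and 10, the same 1,4-addition with an achiral rhodium catalyst should give racemic 7-(benzyloxy)-2-[3,4-bis(benzyloxy)phenyl]chroman-4-one F2. Noyori–Ikariya asymmetric transfer hydrogenation of F2 under kinetic resolution (RuCl(p-cymene)(TsDPEN), HCO2H/Et3N; catalyst antipode that reduces the 2S ketone) should give the 2,4-cis alcohol and leave the 2R ketone behind for separation; the route is rejoined at 12.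

Step 4. Chemoselectivity between the C–I and C–Br bonds may be lost, or the hindered iodide may be reductively dehalogenated. Fallback: setting out from 3, Vilsmeier–Haack formylation (POCl3/DMF; aqueous NaOAc, then K2CO3/MeOH to cleave the O3 formate) at the only free ring carbon should give (2R,3S)-5,7-bis(benzyloxy)-2-[3,4-bis(benzyloxy)phenyl]-8-bromo-3-hydroxychromane-6-carbaldehyde F3. Ionic hydrogenation of this 2,6-dialkoxybenzaldehyde F3 (Et3SiH, TFA, CH2Cl2, 0 °C) should reduce the formyl group to methyl and return to the route at 5, bypassing 4.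

Further compounds
F1 | step 10 | (2R,3S,4S)-7-(benzyloxy)-2-[3,4-bis(benzyloxy)phenyl]chromane-3,4-diol (2,3-trans-3,4-cis) | O[C@H]1c2ccc(OCc3ccccc3)cc2O[C@H](c2ccc(OCc3ccccc3)c(OCc3ccccc3)c2)[C@H]1O
F2 | step 7 | racemic 7-(benzyloxy)-2-[3,4-bis(benzyloxy)phenyl]chroman-4-one | O=C1CC(c2ccc(OCc3ccccc3)c(OCc3ccccc3)c2)Oc2cc(OCc3ccccc3)ccc12
F3 | step 4 | (2R,3S)-5,7-bis(benzyloxy)-2-[3,4-bis(benzyloxy)phenyl]-8-bromo-3-hydroxychromane-6-carbaldehyde | O=Cc1c(OCc3ccccc3)c2c(c(Br)c1OCc3ccccc3)O[C@H](c1ccc(OCc3ccccc3)c(OCc3ccccc3)c1)[C@@H](O)C2
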